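## The problem

The target is a germacranolide. It has a ten-membered carbocycle (C1–C10) whose C6–C7 edge carries a butenolide (O–C6, C7=C11, C12 carbonyl, C13 acetoxymethyl). It also carries a C1 ketone, a cis-4,5-epoxide with the C15 methyl on C4, a free C9 hydroxyl, a C8 methacrylate and the C14 methyl on C10. Six stereocentres (4R,5S,6S,8R,9R,10S) lie in two groups, C4–C6 and C8–C10, on a medium ring that is costly to close and conformationally hard to predict. The epoxide can be made enantiopure at the start and can then steer the face on which C7–C10 are built and, later, hydride delivery to C6. C8 cannot be set directly with C9 and C10, because the target has the C8 and C9 oxygens trans while a reactive cis-dienophile delivers them cis; C8 therefore needs one inversion. Several groups will not survive rough treatment: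

- the β-hydroxy ketone (C9–OH/C1=O) is prone to retro-aldol cleavage, dehydration and epimerisation at C10;
- the γ-hydrogen of the butenolide at C6 lies next to the epoxide, so base can open the epoxide by vinylogous elimination;
- the epoxide is acid-sensitive, with the C1 carbonyl across the ring;
- the methacrylate is sensitive to ozone, radicals and nucleophiles;
- a free C8 hydroxyl can translactonise.

Strong base or acid is therefore confined to the stage before the ten-membered ring exists, and the two esters come last. The enabling feature is that C1 (ketone) and C6 (lactone O–CH) face each other across the ring and both bear oxygen. A C1=C6 double bond turns the ring into an octalin in which ring A (C1, C6, C7–C10) is a cyclohexene with cis oxygens at C8/C9, and ring B (C1–C6) holds the epoxide.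

## Retrosynthesis

**C8–O ester, with inversion (37 ⇒ 35 + 36).** The methacrylate is the most fragile group and goes on last. A Mitsunobu esterification of the 8-epi diol 35 with methacrylic acid 36 installs it and corrects C8 in one operation. The alternative, a trans-dioxygenated dienophile giving C8 directly, would be far less reactive. The forward step must pick the allylic C8–OH over the C9–OH.

**Butenolide: C7=C11 and the C6–O acyl bond (35 ⇐ 34 ⇐ 33 ⇐ 32 ⇐ 31 ⇐ 30 ⇐ 29 ⇐ 23 + 28).** An intramolecular Horner–Wadsworth–Emmons reaction of the α-acyloxy ketone 31 forms the tetrasubstituted alkene regiospecifically under mild base. C13 travels as a PMB ether in acid 28, because an acetoxy group β to the phosphonate carbanion would be expelled. The precursor 23 is a plain C6 carbinol with protected oxygens at C7–C9.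

**Reconnection C1=C6 (23 ⇐ 22 ⇐ 20).** The C1 and C6 carbonyls of diketone 22 are the ozonolysis products of the ring-fusion alkene of octalin 20. This removes any macrocyclisation and delivers C1 at its final oxidation level. Other transannular reconnections would need extra leaving groups or stereocentres. The forward sequence asks for reduction of C6 only, from one face.

**Ring A: C7–C8 and C9–C10 (20 ⇐ 19 ⇐ 17 ⇐ 16 ⇐ 15 ⇐ 13 + 14).** Ring A of 15 is the Diels–Alder adduct of the bis-exocyclic diene 13 and vinylene carbonate 14. Two bonds and four stereocentres arise at once; an aldol or metathesis closure of ring A would set them one by one. Silicon at C7 is a masked hydroxyl whose alkene geometry is fixed by the diene synthesis. The reaction must be endo and anti to the epoxide oxygen.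

**Ring B: C1–C6 (13 ⇐ 11).** Reductive coupling of the 1,7-diyne 11 on zirconocene forms ring B. The metallacycle fixes both exocyclic alkene geometries, which olefination of a cyclohexanedione would not.

**Diyne from nerol (11 ⇐ 9 ⇐ 8 ⇐ 7 ⇐ 4 ⇐ 3 ⇐ 2 ⇐ 1, with 5).** Sharpless epoxidation of nerol 1 gives 2; the Z-alkene maps onto the cis-epoxide with C15 in place. The alcohol terminus becomes the silylated alkyne (C6≡C7). The prenyl terminus is a masked aldehyde (C1) that becomes the methyl alkyne (C1≡C10, C14). The second homologation avoids K2CO3/MeOH and butyllithium, which would cleave the alkynyl–silicon bond.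

**Acid 28 (⇐ 27 ⇐ 24 + 25 + formaldehyde).** Knoevenagel condensation of allyl diethylphosphonoacetate 24 with formaldehyde, conjugate addition of PMB alcohol 25, and deallylation.

## Roads not taken

**Alternative 1:** The cut is C7–C8 together with O–C6. In the forward step Pd(PPh3)4 with i-Pr2NEt inserts into a C8–iodine bond of an acyclic allenoic acid; the carboxylate adds to the allene at C6 and reductive elimination joins C7 to C8, giving diene A1. Its merits are real: ring and butenolide form in one convergent step, C13 is already oxygenated, and the route to the ring system is shorter than the one chosen here. Its weak points for this target: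

- a strained ten-membered 4Z,8E-diene is closed by a cross-coupling;
- A1 still lacks the epoxide and both oxygens at C8/C9, so four stereocentres must be set on a flexible macrocycle;
- the two alkenes must be told apart, and the E-alkene needs a regiodifferentiated dioxygenation.

The chosen plan is longer, but it sets C8–C10 by a stereospecific cycloaddition on a six-membered ring and takes C4/C5 from a reagent-controlled epoxidation.

**Alternative 2:** The cut is C5–C6. MgBr2·OEt2 chelates a C5 aldehyde to the C4 PMB ether and C6 of a tethered silyloxyfuran attacks it, closing the ring to carbinol A2. Every oxygen is at its final oxidation level and C8–C10 come from reagent-controlled acyclic chemistry, so fewer redox steps follow the ring closure than in the chosen plan; in that respect it is the better route. Against it stand: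

- a ten-membered ring closed by an aldol reaction at high dilution;
- C5/C6 selectivity that depends on the macrocyclic transition state;
- a late epoxide closure by the tertiary C4 oxygen next to the acidic C6–H, plus dithiane removal;
- a long linear synthesis of the acyclic precursor.

The chosen plan needs no cyclisation event for the ten-membered ring and gets three contiguous centres from one step.

**Alternative 3:** The cut is C6–C7, made by ring contraction. Lithiation at C6 of a thirteen-membered bis-allylic ether triggers a [2,3]-Wittig shift to the homoallylic alcohol A3. The larger ring is easier to close, the contraction has good precedent for ten-membered carbocycles, and the C6 hydroxyl can direct the C4–C5 epoxidation. This is arguably better control of C4–C6 than the ring reduction used here. Its weak points: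

- the site of lithiation and [1,2] versus [2,3] selectivity;
- a C7 stereocentre that is made only to be destroyed;
- several steps to oxidise C12 and to move the double bond from C11=C13 into C7=C11 with oxygen at C13.

The chosen plan sets against this an epoxide fixed in step 1 and a butenolide formed directly at the right oxidation level.

Key step: step 9

Assumptions:

- Atom numbers C1–C15 are those of the target and are used for all intermediates. "Down" means the face of ring A opposite the epoxide oxygen.
- Compounds 27–31 are carried as mixtures at the phosphonate-bearing carbon, which becomes sp2 in step 21.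
- Compounds 23 and 30 may rest as transannular hemiketals; they are written in the open hydroxy ketone form that reacts.
- TBS = tert-butyldimethylsilyl, TES = triethylsilyl, PMB = 4-methoxybenzyl, Bn = benzyl.

## Route

Step 1
Reactants: 1 nerol
Product: 2 (2S,3R)-2,3-epoxynerol
Conditions: Ti(OiPr)4 (cat.), L-(+)-diethyl tartrate (cat.), t-BuOOH, 4 Å MS, CH2Cl2, −20 °C
Reagents that add atoms: tert-butyl hydroperoxide, CC(C)(C)OO
Why: Sharpless asymmetric epoxidation; the L-(+)-tartrate titanium complex delivers oxygen to the allylic alkene only and sets C4 (R) and C5 (S) of the target, while the remote alkene lacks the directing hydroxyl.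

Step 2
Reactants: 2 (2S,3R)-2,3-epoxynerol
Product: 3 (2R,3R)-3-methyl-3-(4-methylpent-3-enyl)oxirane-2-carbaldehyde
Conditions: PhI(OAc)2, TEMPO (cat.), CH2Cl2, rt
Reagents that add atoms: none
Why: TEMPO/PhI(OAc)2 oxidation of a primary epoxy alcohol; non-acidic conditions leave the epoxide intact, and the aldehyde is used crude.

Step 3
Reactants: 3 (2R,3R)-3-methyl-3-(4-methylpent-3-enyl)oxirane-2-carbaldehyde
Product: 4 (2S,3R)-2-ethynyl-3-methyl-3-(4-methylpent-3-enyl)oxirane
Conditions: dimethyl (1-diazo-2-oxopropyl)phosphonate, K2CO3, MeOH, 0 °C → rt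
Reagents that add atoms: dimethyl (1-diazo-2-oxopropyl)phosphonate, CC(=O)C(=[N+]=[N-])P(=O)(OC)OC
Why: Ohira–Bestmann homologation, which works on epoxy aldehydes; no silicon is present yet, so the methanolic base is harmless. The new carbon is C7.

Step 4
Reactants: 4 (2S,3R)-2-ethynyl-3-methyl-3-(4-methylpent-3-enyl)oxirane; 5 benzylchlorodimethylsilane
Product: 7 benzyl{[(2S,3R)-3-methyl-3-(4-methylpent-3-enyl)oxiran-2-yl]ethynyl}dimethylsilane, via lithium acetylide 6 (not isolated)
Conditions: n-BuLi, THF, −78 °C; then 5, −78 → 0 °C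
Reagents that add atoms: none
Why: Deprotonation and C-silylation of a terminal alkyne; the benzyldimethylsilyl group is the oxidisable silicon that later becomes the C7 oxygen.

Step 5
Reactants: 7 benzyl{[(2S,3R)-3-methyl-3-(4-methylpent-3-enyl)oxiran-2-yl]ethynyl}dimethylsilane
Product: 8 3-[(2R,3S)-3-{[benzyl(dimethyl)silyl]ethynyl}-2-methyloxiran-2-yl]propanal
Conditions: O3, pyridine, CH2Cl2, −78 °C (Sudan Red 7B end point)
Reagents that add atoms: ozone, [O-][O+]=O
Why: Pyridine-mediated ozonolysis gives the aldehyde directly; the electron-rich trisubstituted alkene reacts far faster than the silyl alkyne or the arene. The aldehyde carbon is C1.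

Step 6
Reactants: 8 3-[(2R,3S)-3-{[benzyl(dimethyl)silyl]ethynyl}-2-methyloxiran-2-yl]propanal
Product: 9 benzyl{[(2S,3R)-3-(but-3-ynyl)-3-methyloxiran-2-yl]ethynyl}dimethylsilane
Conditions: Me3SiCHN2, LDA, THF, −78 °C → rt
Reagents that add atoms: (trimethylsilyl)diazomethane, C[Si](C)(C)C=[N+]=[N-]
Why: Colvin rearrangement (aldehyde to terminal alkyne via an alkylidene carbene); it is used in place of a second Ohira–Bestmann reaction because K2CO3/MeOH would cleave the alkynyl–silicon bond. The new carbon is C10.

Step 7
Reactants: 9 benzyl{[(2S,3R)-3-(but-3-ynyl)-3-methyloxiran-2-yl]ethynyl}dimethylsilane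
Product: 11 benzyl{[(2S,3R)-3-methyl-3-(pent-3-ynyl)oxiran-2-yl]ethynyl}dimethylsilane, via lithium acetylide 10 (not isolated)
Conditions: LDA, THF, −78 °C; then MeI, −78 °C → rt
Reagents that add atoms: iodomethane, CI
Why: Alkylation of a lithium acetylide adds C14; the amide base does not attack silicon as an alkyllithium could.

Step 8
Reactants: 11 benzyl{[(2S,3R)-3-methyl-3-(pent-3-ynyl)oxiran-2-yl]ethynyl}dimethylsilane
Product: 13 benzyl{(Z)-[(1R,4E,6S)-4-ethylidene-1-methyl-7-oxabicyclo[4.1.0]heptan-5-ylidene]methyl}dimethylsilane, via zirconacyclopentadiene 12 (not isolated)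
Conditions: Cp2ZrCl2, n-BuLi (2 equiv), THF, −78 °C; then 11, −78 °C → rt; then MeOH, aq NaHCO3
Reagents that add atoms: none
Why: Negishi reductive cyclisation of a 1,7-diyne; oxidative coupling on divalent zirconocene forms C1–C6 and a metallacycle in which both Zr–C bonds point inward. Protonolysis with retention puts hydrogen inward and CH3 and Si outward (E at C1=C10, Z by CIP at C6=C7).

Step 9
Reactants: 13 benzyl{(Z)-[(1R,4E,6S)-4-ethylidene-1-methyl-7-oxabicyclo[4.1.0]heptan-5-ylidene]methyl}dimethylsilane; 14 vinylene carbonate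
Product: 15 epoxy octalin carbonate (4R,5S,7S,8R,9R,10R): C1=C6 octalin with 4,5-epoxide, cis-8,9-carbonate, 7-SiMe2Bn and 10-CH3, the four ring-A substituents all down
Conditions: 14 (5 equiv), BHT (cat.), toluene, sealed tube, 150 °C
Reagents that add atoms: none
Why: Concerted suprafacial thermal [4+2] cycloaddition of normal electron demand between the s-cis-locked diene C10=C1–C6=C7 and the cis-enediol equivalent 14; it forms C7–C8 and C9–C10 and closes ring A as a cycloaddition, while the five-membered carbonate is carried in cis-fused. The closest known reaction types are Diels–Alder reactions of 1,2-bis(alkylidene)cyclohexanes and of vinylene carbonate with (E,E)-1,4-disubstituted dienes, which give all-cis adducts. C7 and C10 are set by the diene geometry: both substituents are outward, so Si and CH3 end up cis. C8 and C9 are set by the cis geometry of 14 and by the endo (Alder) alignment of the carbonate under the diene, which places both oxygens cis to Si and CH3. The absolute sense of all four centres comes from the epoxide: bonding occurs on the diene face opposite the C5 oxygen, as with arene oxides, because that oxygen shields its own face and repels the carbonate oxygens. The step therefore needs endo and anti selectivity, secured by secondary overlap with the carbonate and by the allylic C–O bond; the outward ethylidene methyl rules out a [1,5]-hydrogen shift of the diene. C9 and C10 emerge correctly related to C4/C5, C8 is deliberately epimeric (inverted in step 25), and C7 later becomes sp2.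

Step 10
Reactants: 15 epoxy octalin carbonate
Product: 16 epoxy octalin 8,9-diol (7-SiMe2Bn, 8-OH, 9-OH and 10-CH3 all down)
Conditions: K2CO3 (cat.), MeOH, 0 °C → rt
Reagents that add atoms: none
Why: Transesterification of a cyclic carbonate, done while the molecule is still a robust octalin; the cis β-hydroxysilane does not undergo Peterson elimination under weak base.

Step 11
Reactants: 16 epoxy octalin 8,9-diol
Product: 17 8,9-bis-TBS ether of 16
Conditions: TBSOTf, 2,6-lutidine, CH2Cl2, −78 → 0 °C
Reagents that add atoms: tert-butyldimethylsilyl triflate, CC(C)(C)[Si](C)(C)OS(=O)(=O)C(F)(F)F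
Why: Silylation of a hindered cis-diol with a silyl triflate at low temperature; silyl ethers are chosen because they can be removed at the end without base.

Step 12
Reactants: 17 8,9-bis-TBS ether
Product: 19 C7 allylic alcohol (7-OH down; 8,9-bis-TBS ether), via silanol 18 (not isolated)
Conditions: TBAF, THF, 0 °C; then KHCO3, 30% H2O2, MeOH, rt
Reagents that add atoms: hydrogen peroxide, OO
Why: Tamao–Fleming oxidation of a benzyldimethylsilyl group; fluoride removes the benzyl group and the silanol is oxidised with retention at C7, as in the oxidation of allylic silanes to allylic alcohols. The hindered secondary TBS ethers should outlast the short fluoride exposure at 0 °C.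

Step 13
Reactants: 19 C7 allylic alcohol
Product: 20 7-TES ether of 19
Conditions: TESOTf, 2,6-lutidine, CH2Cl2, −78 °C
Reagents that add atoms: triethylsilyl triflate, CC[Si](CC)(CC)OS(=O)(=O)C(F)(F)F
Why: Silylation; TES is removable in the presence of TBS, and a bulky non-chelating group on O7 supports Felkin control in step 15.

Step 14
Reactants: 20 7-TES ether
Product: 22 ten-membered 1,6-diketone (4,5-epoxide, 7-OTES, 8,9-bis-OTBS, 10-CH3), via ozonide 21 (not isolated)
Conditions: O3, CH2Cl2, −78 °C; then PPh3, −78 °C → rt
Reagents that add atoms: ozone, [O-][O+]=O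
Why: Ozonolysis of the ring-fusion alkene, the classical octalin to cyclodecane-1,6-dione cleavage; neutral reduction of the ozonide avoids transannular aldol reaction and C10 epimerisation. No stereocentre is formed.

Step 15
Reactants: 22 ten-membered 1,6-diketone
Product: 23 (6R)-C6 carbinol with the C1 ketone intact
Conditions: Zn(BH4)2, Et2O, −30 °C
Reagents that add atoms: none
Why: Chelation-controlled reduction of an α,β-epoxy ketone; zinc bridges the C6 carbonyl and the epoxide oxygen, which activates C6 over C1, and hydride enters from the C5–H side to give the anti epoxy alcohol (6R). The Felkin preference from the C7 silyloxy group points the same way.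

Step 16
Reactants: 24 allyl diethylphosphonoacetate; 25 4-methoxybenzyl alcohol
Product: 27 allyl 2-(diethoxyphosphoryl)-3-(4-methoxybenzyloxy)propanoate, via phosphonoacrylate 26 (not isolated)
Conditions: (CH2O)n, 25 (3 equiv), piperidine (cat.), toluene, 80 °C
Reagents that add atoms: paraformaldehyde (formaldehyde unit), C=O
Why: Knoevenagel condensation followed by oxa-Michael addition of the alcohol, the known course of phosphonoacetate/formaldehyde condensations in alcohols.

Step 17
Reactants: 27 allyl 2-(diethoxyphosphoryl)-3-(4-methoxybenzyloxy)propanoate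
Product: 28 2-(diethoxyphosphoryl)-3-(4-methoxybenzyloxy)propanoic acid
Conditions: Pd(PPh3)4 (cat.), morpholine, THF, rt; then aq KHSO4
Reagents that add atoms: none
Why: Tsuji–Trost deallylation frees the acid without hydroxide, which would trigger retro-Michael loss of the alkoxide.

Step 18
Reactants: 23 (6R)-C6 carbinol; 28 2-(diethoxyphosphoryl)-3-(4-methoxybenzyloxy)propanoic acid
Product: 29 C6 phosphonoacetate ester of 23
Conditions: DCC, DMAP (cat.), CH2Cl2, 0 °C → rt
Reagents that add atoms: none
Why: Steglich esterification; α-phosphono acids acylate hindered secondary alcohols well, and acylation drains any hemiketal form of 23.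

Step 19
Reactants: 29 C6 phosphonoacetate ester
Product: 30 C7 alcohol (TES removed)
Conditions: HF·pyridine, pyridine, THF, 0 °C
Reagents that add atoms: none
Why: Buffered HF·pyridine cleaves a secondary TES ether much faster than secondary TBS ethers and leaves the epoxide and the ester alone.

Step 20
Reactants: 30 C7 alcohol
Product: 31 C7 ketone (α-acyloxy ketone)
Conditions: Dess–Martin periodinane, pyridine, CH2Cl2, 0 °C → rt
Reagents that add atoms: none
Why: Dess–Martin oxidation of a hindered secondary alcohol under buffered, near-neutral conditions.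

Step 21
Reactants: 31 C7 ketone
Product: 32 butenolide (13-OPMB, 8,9-bis-OTBS, C8 epimeric)
Conditions: LiCl, DBU, MeCN, 0 °C
Reagents that add atoms: none
Why: Intramolecular Horner–Wadsworth–Emmons reaction under Masamune–Roush conditions; the lithium-chelated phosphonate is the most acidic site, and its five-membered addition to the adjacent C7 ketone followed by phosphate loss forms C7=C11 faster than β-elimination pathways can compete.

Step 22
Reactants: 32 butenolide
Product: 33 C13 primary alcohol
Conditions: DDQ, CH2Cl2/pH 7 buffer, 0 °C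
Reagents that add atoms: none
Why: Oxidative cleavage of a PMB ether under neutral conditions that the epoxide, butenolide and silyl ethers tolerate.

Step 23
Reactants: 33 C13 primary alcohol
Product: 34 C13 acetate
Conditions: Ac2O, pyridine, DMAP (cat.), CH2Cl2, 0 °C
Reagents that add atoms: acetic anhydride, CC(=O)OC(C)=O
Why: Acetylation of the only free hydroxyl.

Step 24
Reactants: 34 C13 acetate
Product: 35 8,9-diol (8-epi, 8-O-demethacryloyl target)
Conditions: HF·pyridine, pyridine, THF, 0 °C → rt
Reagents that add atoms: none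
Why: Fluoride-mediated removal of both TBS ethers under mildly acidic buffered conditions, which avoids the base that the β-hydroxy ketone and the butenolide cannot bear.

Step 25
Reactants: 35 8,9-diol; 36 methacrylic acid
Product: 37 CNP0185951.2
Conditions: PPh3, DIAD, toluene, 0 °C
Reagents that add atoms: none
Why: Mitsunobu esterification; the allylic C8 hydroxyl next to the sp2 C7 is the better SN2 site, and displacement by methacrylate inverts C8 to the 8R configuration while C9–OH stays free.

## Compound list

1 | nerol, (2Z)-3,7-dimethylocta-2,6-dien-1-ol | CC(C)=CCC/C(C)=C\CO | starting material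
2 | (2S,3R)-2,3-epoxynerol | CC(C)=CCC[C@@]1(C)O[C@H]1CO | intermediate
3 | (2R,3R)-3-methyl-3-(4-methylpent-3-enyl)oxirane-2-carbaldehyde | CC(C)=CCC[C@@]1(C)O[C@H]1C=O | intermediate
4 | (2S,3R)-2-ethynyl-3-methyl-3-(4-methylpent-3-enyl)oxirane | CC(C)=CCC[C@@]1(C)O[C@H]1C#C | intermediate
5 | benzylchlorodimethylsilane | C[Si](C)(Cl)Cc1ccccc1 | starting material
6 | lithium acetylide of 4 | CC(C)=CCC[C@@]1(C)O[C@H]1C#C[Li] | intermediate
7 | benzyl{[(2S,3R)-3-methyl-3-(4-methylpent-3-enyl)oxiran-2-yl]ethynyl}dimethylsilane | CC(C)=CCC[C@@]1(C)O[C@H]1C#C[Si](C)(C)Cc1ccccc1 | intermediate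
8 | 3-[(2R,3S)-3-{[benzyl(dimethyl)silyl]ethynyl}-2-methyloxiran-2-yl]propanal | O=CCC[C@@]1(C)O[C@H]1C#C[Si](C)(C)Cc1ccccc1 | intermediate
9 | benzyl{[(2S,3R)-3-(but-3-ynyl)-3-methyloxiran-2-yl]ethynyl}dimethylsilane | C#CCC[C@@]1(C)O[C@H]1C#C[Si](C)(C)Cc1ccccc1 | intermediate
10 | lithium acetylide of 9 | [Li]C#CCC[C@@]1(C)O[C@H]1C#C[Si](C)(C)Cc1ccccc1 | intermediate
11 | benzyl{[(2S,3R)-3-methyl-3-(pent-3-ynyl)oxiran-2-yl]ethynyl}dimethylsilane (epoxy 1,7-diyne) | CC#CCC[C@@]1(C)O[C@H]1C#C[Si](C)(C)Cc1ccccc1 | intermediate
12 | zirconacyclopentadiene (Cp2Zr bonded to C7 and C10 of the cyclised diyne) | CC1=C2CC[C@@]3(C)O[C@H]3C2=C([Si](C)(C)Cc4ccccc4)[Zr]1(C5C=CC=C5)C6C=CC=C6 | intermediate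
13 | benzyl{(Z)-[(1R,4E,6S)-4-ethylidene-1-methyl-7-oxabicyclo[4.1.0]heptan-5-ylidene]methyl}dimethylsilane (diene, CH3 and Si outward) | C/C=C1\CC[C@@]2(C)O[C@H]2/C1=C\[Si](C)(C)Cc1ccccc1 | intermediate
14 | vinylene carbonate (1,3-dioxol-2-one) | O=C1OC=CO1 | starting material
15 | epoxy octalin carbonate, (4R,5S,7S,8R,9R,10R): 7-SiMe2Bn, cis-8,9-carbonate and 10-CH3 all cis and anti to the epoxide oxygen | C[C@H]1[C@H]2OC(=O)O[C@H]2[C@@H]([Si](C)(C)Cc2ccccc2)C2=C1CC[C@@]1(C)O[C@H]12 | intermediate
16 | epoxy octalin 8,9-diol (all-cis 7-Si, 8-OH, 9-OH, 10-CH3) | C[C@H]1[C@@H](O)[C@@H](O)[C@@H]([Si](C)(C)Cc2ccccc2)C2=C1CC[C@@]1(C)O[C@H]12 | intermediate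
17 | 8,9-bis-TBS ether of 16 | C[C@H]1[C@@H](O[Si](C)(C)C(C)(C)C)[C@@H](O[Si](C)(C)C(C)(C)C)[C@@H]([Si](C)(C)Cc2ccccc2)C2=C1CC[C@@]1(C)O[C@H]12 | intermediate
18 | C7 dimethylsilanol (benzyl removed from 17) | C[C@H]1[C@@H](O[Si](C)(C)C(C)(C)C)[C@@H](O[Si](C)(C)C(C)(C)C)[C@@H]([Si](C)(C)O)C2=C1CC[C@@]1(C)O[C@H]12 | intermediate
19 | C7 allylic alcohol, 8,9-bis-TBS ether (7-OH cis to 8-OTBS) | C[C@H]1[C@@H](O[Si](C)(C)C(C)(C)C)[C@@H](O[Si](C)(C)C(C)(C)C)[C@@H](O)C2=C1CC[C@@]1(C)O[C@H]12 | intermediate
20 | 7-TES ether of 19 | C[C@H]1[C@@H](O[Si](C)(C)C(C)(C)C)[C@@H](O[Si](C)(C)C(C)(C)C)[C@@H](O[Si](CC)(CC)CC)C2=C1CC[C@@]1(C)O[C@H]12 | intermediate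
21 | ozonide of 20 (1,2,4-trioxolane bridging C1 and C6; configuration at C1/C6 not defined) | C[C@H]1[C@@H](O[Si](C)(C)C(C)(C)C)[C@@H](O[Si](C)(C)C(C)(C)C)[C@@H](O[Si](CC)(CC)CC)C23OOC1(O2)CC[C@@]1(C)O[C@H]13 | intermediate
22 | ten-membered 1,6-diketone (4,5-epoxide, 7-OTES, 8,9-bis-OTBS, 10-CH3) | C[C@H]1[C@@H](O[Si](C)(C)C(C)(C)C)[C@@H](O[Si](C)(C)C(C)(C)C)[C@@H](O[Si](CC)(CC)CC)C(=O)[C@@H]2O[C@]2(C)CCC1=O | intermediate
23 | (6R)-C6 carbinol, C1 ketone | C[C@H]1[C@@H](O[Si](C)(C)C(C)(C)C)[C@@H](O[Si](C)(C)C(C)(C)C)[C@@H](O[Si](CC)(CC)CC)[C@H](O)[C@@H]2O[C@]2(C)CCC1=O | intermediate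
24 | allyl diethylphosphonoacetate | C=CCOC(=O)CP(=O)(OCC)OCC | starting material
25 | 4-methoxybenzyl alcohol | COc1ccc(CO)cc1 | starting material
26 | allyl 2-(diethoxyphosphoryl)acrylate | C=CCOC(=O)C(=C)P(=O)(OCC)OCC | intermediate
27 | allyl 2-(diethoxyphosphoryl)-3-(4-methoxybenzyloxy)propanoate | C=CCOC(=O)C(COCc1ccc(OC)cc1)P(=O)(OCC)OCC | intermediate
28 | 2-(diethoxyphosphoryl)-3-(4-methoxybenzyloxy)propanoic acid | OC(=O)C(COCc1ccc(OC)cc1)P(=O)(OCC)OCC | intermediate
29 | C6 ester of 23 with acid 28 | C[C@H]1[C@@H](O[Si](C)(C)C(C)(C)C)[C@@H](O[Si](C)(C)C(C)(C)C)[C@@H](O[Si](CC)(CC)CC)[C@H](OC(=O)C(COCc2ccc(OC)cc2)P(=O)(OCC)OCC)[C@@H]2O[C@]2(C)CCC1=O | intermediate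
30 | C7 alcohol (29 without TES) | C[C@H]1[C@@H](O[Si](C)(C)C(C)(C)C)[C@@H](O[Si](C)(C)C(C)(C)C)[C@@H](O)[C@H](OC(=O)C(COCc2ccc(OC)cc2)P(=O)(OCC)OCC)[C@@H]2O[C@]2(C)CCC1=O | intermediate
31 | C7 ketone (1,7-diketone, C6 phosphonoacetate) | C[C@H]1[C@@H](O[Si](C)(C)C(C)(C)C)[C@@H](O[Si](C)(C)C(C)(C)C)C(=O)[C@H](OC(=O)C(COCc2ccc(OC)cc2)P(=O)(OCC)OCC)[C@@H]2O[C@]2(C)CCC1=O | intermediate
32 | butenolide: 13-O-PMB, 8,9-bis-O-TBS, 8-epi, 8-O-demethacryloyl analogue of the target | CC(C)(C)[Si](C)(C)O[C@H]1C2=C(COCc3ccc(OC)cc3)C(=O)O[C@@H]2[C@@H]2O[C@]2(C)CCC(=O)[C@@H](C)[C@H]1O[Si](C)(C)C(C)(C)C | intermediate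
33 | C13 primary alcohol (32 without PMB) | CC(C)(C)[Si](C)(C)O[C@H]1C2=C(CO)C(=O)O[C@@H]2[C@@H]2O[C@]2(C)CCC(=O)[C@@H](C)[C@H]1O[Si](C)(C)C(C)(C)C | intermediate
34 | C13 acetate, 8,9-bis-TBS ether | CC(C)(C)[Si](C)(C)O[C@H]1C2=C(COC(C)=O)C(=O)O[C@@H]2[C@@H]2O[C@]2(C)CCC(=O)[C@@H](C)[C@H]1O[Si](C)(C)C(C)(C)C | intermediate
35 | 8,9-diol: 8-epi, 8-O-demethacryloyl target | O[C@H]1C2=C(COC(C)=O)C(=O)O[C@@H]2[C@@H]2O[C@]2(C)CCC(=O)[C@@H](C)[C@H]1O | intermediate
36 | methacrylic acid | C=C(C)C(=O)O | starting material
37 | CNP0185951.2 (4R,5S,6S,8R,9R,10S) | C=C(C)C(=O)O[C@@H]1C2=C(COC(C)=O)C(=O)O[C@@H]2[C@@H]2O[C@]2(C)CCC(=O)[C@@H](C)[C@H]1O | target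

## Step count and least certain steps

Total step count: 25. Longest linear sequence: 23 steps (steps 1–15 and 18–25, from nerol); steps 16–17 are a two-step side branch to acid 28.

**Step 9 (key step).** Most likely to go wrong: slow cycloaddition at the hindered silyl-bearing terminus, so that polymerisation of 14, erosion of the endo preference and thermal isomerisation of the dienyl epoxide take over. Fallback, from 13 to 19, with the benzyl group taken off silicon before the cycloaddition:

- TBAF (THF, 0 °C) on the vinylsilane 13 gives dienylsilanol F1; a vinyl–silicon bond is not cleaved by fluoride.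
- F1 and 14 give silanol carbonate F2; the terminus is smaller and the Si–OH can hydrogen-bond to the carbonate ring oxygen only in the endo arrangement.
- K2CO3/MeOH gives silanol diol F3.
- Excess TBSOTf/2,6-lutidine caps both carbinols and the silanol, giving the tris-silylated compound F4.
- H2O2, KF, KHCO3 (THF/MeOH) oxidises the siloxane C–Si bond with retention to 19.

No fluoride then meets an allylsilane.

**Step 8.** Most likely to go wrong: β-elimination of the propargylic C–O bond (opening of the epoxide to an allenylzirconium alkoxide) from the alkyne complex before the second alkyne inserts. Fallback, from 11 directly to 13: catalytic reductive cyclisation with Pd2(dba)3·CHCl3, P(o-tol)3, AcOH and Et3SiH (benzene, rt). A hydridopalladium acetate adds syn to one alkyne, the alkenylpalladium adds syn to the other, and the silane replaces palladium by hydrogen with retention. This gives the same outward geometry without a stoichiometric oxophilic metal and makes no new compound.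

**Step 12.** Most likely to go wrong: fluoride-induced cleavage of the allyl–silicon bond (protodesilylation with allylic shift) instead of the benzyl–silicon bond, and loss or migration of a TBS group. Fallback, from 17 to 19, without fluoride activation:

- Dimethyldioxirane epoxidises C1=C6 anti to silicon, giving the β-silyl epoxide F5.
- PPTS in MeOH triggers anti (Peterson-type) elimination to the tertiary allylic alcohol F6 (C6=C7, C1–OH).
- Pyridinium chlorochromate, C5H5NH[CrO3Cl], effects the oxidative 1,3-transposition (Dauben–Babler) to enone F7 (C7 ketone, C1=C6).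
- NaBH4/CeCl3 reduces F7 to 19; its C7 epimer would converge at ketone 31 as well.

**Step 15.** Most likely to go wrong: hydride delivery from the wrong face of the flexible ring, or competing reduction at C1.

**Step 25.** Most likely to go wrong: activation of the C9 hydroxyl instead of C8, elimination at the β-hydroxy ketone, or translactonisation of the free C8–OH onto C12. Fallback, from 35 to 37:

- SOCl2/Et3N gives cyclic sulfite F8.
- RuCl3·xH2O (cat.)/NaIO4 gives cyclic sulfate F9.
- Cesium methacrylate (from 36 and Cs2CO3, DMF, rt) opens F9 at the allylic C8 with inversion, giving the C9 sulfate monoester F10.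
- Catalytic H2SO4 and water in THF hydrolyse F10 to 37.

## Further compounds

F1 | step 9 | dienylsilanol (13 with Si–OH in place of Si–CH2Ph) | C/C=C1\CC[C@@]2(C)O[C@H]2/C1=C\[Si](C)(C)O
F2 | step 9 | silanol carbonate (15 with Si–OH in place of Si–CH2Ph) | C[C@H]1[C@H]2OC(=O)O[C@H]2[C@@H]([Si](C)(C)O)C2=C1CC[C@@]1(C)O[C@H]12
F3 | step 9 | silanol diol (16 with Si–OH in place of Si–CH2Ph) | C[C@H]1[C@@H](O)[C@@H](O)[C@@H]([Si](C)(C)O)C2=C1CC[C@@]1(C)O[C@H]12
F4 | step 9 | tris-silylated compound (8,9-bis-TBS ether, C7–SiMe2–O–TBS) | C[C@H]1[C@@H](O[Si](C)(C)C(C)(C)C)[C@@H](O[Si](C)(C)C(C)(C)C)[C@@H]([Si](C)(C)O[Si](C)(C)C(C)(C)C)C2=C1CC[C@@]1(C)O[C@H]12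
F0 | step 8 | none | none
F5 | step 12 | β-silyl epoxide (1,6-epoxide of 17; configuration at C1/C6 not defined) | C[C@H]1[C@@H](O[Si](C)(C)C(C)(C)C)[C@@H](O[Si](C)(C)C(C)(C)C)[C@@H]([Si](C)(C)Cc2ccccc2)C23OC21CC[C@@]1(C)O[C@H]13
F6 | step 12 | tertiary allylic alcohol (C6=C7, C1–OH; configuration at C1 not defined) | C[C@H]1[C@@H](O[Si](C)(C)C(C)(C)C)[C@@H](O[Si](C)(C)C(C)(C)C)C=C2[C@@H]3O[C@]3(C)CCC12O
F7 | step 12 | enone (C7 ketone, C1=C6, 8,9-bis-TBS ether) | C[C@H]1[C@@H](O[Si](C)(C)C(C)(C)C)[C@@H](O[Si](C)(C)C(C)(C)C)C(=O)C2=C1CC[C@@]1(C)O[C@H]12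
F8 | step 25 | cyclic sulfite of 35 | O=S1O[C@H]2C3=C(COC(C)=O)C(=O)O[C@@H]3[C@@H]3O[C@]3(C)CCC(=O)[C@@H](C)[C@H]2O1
F9 | step 25 | cyclic sulfate of 35 | O=S1(=O)O[C@H]2C3=C(COC(C)=O)C(=O)O[C@@H]3[C@@H]3O[C@]3(C)CCC(=O)[C@@H](C)[C@H]2O1
F10 | step 25 | C9 hydrogen sulfate of 37 | C=C(C)C(=O)O[C@@H]1C2=C(COC(C)=O)C(=O)O[C@@H]2[C@@H]2O[C@]2(C)CCC(=O)[C@@H](C)[C@H]1OS(=O)(=O)O
A1 | alternative 1 | ten-membered 4Z,8E-diene fused to the butenolide, C1 dioxolane, C13 OTBS | C[C@H]1/C=C/C2=C(CO[Si](C)(C)C(C)(C)C)C(=O)O[C@@H]2/C=C(C)\CCC13OCCO3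
A2 | alternative 2 | ten-membered C5 carbinol fused to the butenolide, C1 dithiane, C4 OPMB, 8,9-bis-OTBS | CC(=O)OCC1=C2[C@@H](O[Si](C)(C)C(C)(C)C)[C@H](O[Si](C)(C)C(C)(C)C)[C@H](C)C3(SCCCS3)CC[C@@](C)(OCc3ccc(OC)cc3)[C@H](O)[C@H]2OC1=O
A3 | alternative 3 | ten-membered homoallylic alcohol with exocyclic C11=C13 methylene, 8,9-acetonide, C1 dioxolane | O[C@H]1[C@H](C(=C)CO[Si](C)(C)C(C)(C)C)[C@H]2OC(C)(C)O[C@@H]2[C@H](C)C2(OCCO2)CC/C(C)=C\1
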